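**Retrosynthetic overview**
- Ring labels: A is the ring with OH para to its ether O, B the para-phenylene ring, C the ring with OH ortho to its ether O, D the meta-phenylene ring. All four benzene rings are bought.
- The target comes from double O-demethylation, preceded by exhaustive hydrogenation/hydrogenolysis of a macrocycle. In that macrocycle the A/B bridge is a stilbene C=C and the C/D bridge is an oxirane.
- Key disconnection: the C–C bond and one C–O bond of the oxirane are cut together. This gives an open chain with a benzylic bromide on D and an aldehyde on C. Forward, an intramolecular sulfonium-ylide epoxidation closes the 18-membered ring and the oxirane in one operation.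
- The open chain comes from an Ullmann ether B–O–C (isovanillin), a Wittig bridge A–CH=CH–B, and an SNAr ether D–O–A.
- Ring order: no ring is made in steps 1–4. The macrocycle and the oxirane form together in step 5. The oxirane is erased in step 6.

Assumption: the SMILES carries no stereocentre, no stereo double bond and no fixed planar chirality. The target is therefore treated as achiral and no enantioselective step is needed.

**Step 1**
Reactants: 1 3-hydroxybenzyl alcohol; 2 2-fluoro-5-methoxybenzaldehyde
Product: 3 2-[3-(hydroxymethyl)phenoxy]-5-methoxybenzaldehyde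
Conditions: K2CO3 (2 equiv), DMAc, 140 °C, 16 h, N2
Reagents that add atoms: none
Why: SNAr reaction in which the ortho-formyl group activates the C–F bond and K2CO3 ionises only the phenol, not the benzylic alcohol, so the D–O–A ether forms chemoselectively and no stereocentre arises.

**Step 2**
Reactants: 3 2-[3-(hydroxymethyl)phenoxy]-5-methoxybenzaldehyde; 4 (4-bromobenzyl)triphenylphosphonium bromide
Product: 6 (3-{2-[(Z)-2-(4-bromophenyl)ethenyl]-4-methoxyphenoxy}phenyl)methanol (Z-enriched Z/E mixture), via (4-bromobenzylidene)triphenylphosphorane 5 (not isolated)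
Conditions: K2CO3 (3 equiv), 18-crown-6 (10 mol %), CH2Cl2, reflux, 24 h
Reagents that add atoms: none
Why: Wittig olefination under mild solid–liquid conditions tolerates the free CH2OH and the aryl bromide, the semi-stabilised ylide with an ortho-oxygenated benzaldehyde should give a Z-enriched mixture, and the geometry does not matter because the alkene is hydrogenated in step 6.

**Step 3**
Reactants: 6 (3-{2-[(Z)-2-(4-bromophenyl)ethenyl]-4-methoxyphenoxy}phenyl)methanol; 7 isovanillin (3-hydroxy-4-methoxybenzaldehyde)
Product: 8 3-[4-((Z)-2-{2-[3-(hydroxymethyl)phenoxy]-5-methoxyphenyl}ethenyl)phenoxy]-4-methoxybenzaldehyde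
Conditions: CuI (10 mol %), N,N-dimethylglycine·HCl (30 mol %), Cs2CO3 (2 equiv), 1,4-dioxane, 100 °C, Ar
Reagents that add atoms: none
Why: Ligand-accelerated Ullmann diaryl ether coupling in which the phenoxide of 7 outcompetes the un-ionised primary alcohol, while the aldehyde and the alkene are inert to Cu(I).

**Step 4**
Reactants: 8 3-[4-((Z)-2-{2-[3-(hydroxymethyl)phenoxy]-5-methoxyphenyl}ethenyl)phenoxy]-4-methoxybenzaldehyde
Product: 9 3-[4-((Z)-2-{2-[3-(bromomethyl)phenoxy]-5-methoxyphenyl}ethenyl)phenoxy]-4-methoxybenzaldehyde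
Conditions: PBr3 (0.4 equiv), CH2Cl2, 0 °C, 1 h
Reagents that add atoms: phosphorus tribromide, BrP(Br)Br
Why: SN2 bromination of the only alcohol through its phosphite ester, under conditions (0 °C) where the aromatic aldehyde, the aryl ethers and the stilbene are untouched.

**Step 5**
Reactants: 9 3-[4-((Z)-2-{2-[3-(bromomethyl)phenoxy]-5-methoxyphenyl}ethenyl)phenoxy]-4-methoxybenzaldehyde; 10 tetrahydrothiophene (mediator)
Product: 13 racemic 18-membered macrocycle A–(Z)-CH=CH–B–O–C–(trans-oxirane-2,3-diyl)–D–O–A with OMe on A and on C, via S-benzyl tetrahydrothiophenium bromide 11 (not isolated), via sulfonium benzylide 12 (not isolated)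
Conditions: (i) 10 (5 equiv), MeCN–H2O 9:1, 0.2 M, rt, 16 h; (ii) syringe pump (12 h) into KOH (5 equiv), MeCN–H2O 9:1, final 1 mM, rt
Reagents that add atoms: none
Why: Proposed new method: a macrocyclising Johnson–Corey–Chaykovsky epoxidation in which the sulfide is alkylated by the benzylic bromide, KOH reversibly forms the semi-stabilised benzylide, its carbon adds to the remote aryl aldehyde (closing the 18-membered ring) and the alkoxide then expels tetrahydrothiophene in a 3-exo-tet step (closing the oxirane); reversible addition favours the racemic trans-oxirane, any cis isomer converges because both stereocentres are erased in step 6, and the closest known reaction types are the intermolecular one-pot benzyl bromide/sulfide/base epoxidation of aromatic aldehydes to stilbene oxides and the intramolecular Wittig macrocyclisation of bis(bibenzyl) seco-aldehydes.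

**Step 6**
Reactants: 13 racemic macrocyclic (Z)-stilbene trans-oxirane
Product: 15 macrocyclic bis(bibenzyl) dimethyl ether (O,O'-dimethyl target), via racemic macrocyclic secondary benzylic alcohol 14 (not isolated)
Conditions: H2 (1 atm), 10 % Pd/C, EtOAc–EtOH 1:1, rt; then AcOH, cat. HClO4, H2 (4 bar), 40 °C
Reagents that add atoms: none
Why: Catalytic hydrogenation/hydrogenolysis in which neutral Pd/C saturates the stilbene and cleaves the more activated benzylic C–O bond of the oxirane (next to the p-methoxyaryl ring C) before any acid is present, which avoids Meinwald rearrangement, and acid-promoted benzylic hydrogenolysis then removes the remaining OH and the last stereocentre.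

**Step 7**
Reactants: 15 macrocyclic bis(bibenzyl) dimethyl ether
Product: 16 target CNP0135015.0
Conditions: BBr3 (6 equiv), CH2Cl2, −78 °C to rt, 12 h; H2O
Reagents that add atoms: none
Why: BBr3 ether cleavage in which bromide can attack only the methyl carbons of the boron-complexed aryl methyl ethers, so both diaryl ethers survive and the achiral diphenol is released on hydrolysis.

**Compound list**
1 | 3-hydroxybenzyl alcohol (ring D) | OCc1cccc(O)c1 | starting material
2 | 2-fluoro-5-methoxybenzaldehyde (ring A) | COc1ccc(F)c(C=O)c1 | starting material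
3 | 2-[3-(hydroxymethyl)phenoxy]-5-methoxybenzaldehyde | COc1ccc(Oc2cccc(CO)c2)c(C=O)c1 | intermediate
4 | (4-bromobenzyl)triphenylphosphonium bromide (ring B) | [Br-].Brc1ccc(C[P+](c2ccccc2)(c2ccccc2)c2ccccc2)cc1 | starting material
5 | (4-bromobenzylidene)triphenylphosphorane | Brc1ccc(C=P(c2ccccc2)(c2ccccc2)c2ccccc2)cc1 | intermediate
6 | (3-{2-[(Z)-2-(4-bromophenyl)ethenyl]-4-methoxyphenoxy}phenyl)methanol; Z drawn, minor E isomer carried along | COc1ccc(Oc2cccc(CO)c2)c(/C=C\c2ccc(Br)cc2)c1 | intermediate
7 | isovanillin, 3-hydroxy-4-methoxybenzaldehyde (ring C) | COc1ccc(C=O)cc1O | starting material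
8 | 3-[4-((Z)-2-{2-[3-(hydroxymethyl)phenoxy]-5-methoxyphenyl}ethenyl)phenoxy]-4-methoxybenzaldehyde | COc1ccc(Oc2cccc(CO)c2)c(/C=C\c2ccc(Oc3cc(C=O)ccc3OC)cc2)c1 | intermediate
9 | 3-[4-((Z)-2-{2-[3-(bromomethyl)phenoxy]-5-methoxyphenyl}ethenyl)phenoxy]-4-methoxybenzaldehyde | COc1ccc(Oc2cccc(CBr)c2)c(/C=C\c2ccc(Oc3cc(C=O)ccc3OC)cc2)c1 | intermediate
10 | tetrahydrothiophene | C1CCSC1 | starting material
11 | 1-{3-[2-((Z)-2-{4-[5-formyl-2-methoxyphenoxy]phenyl}ethenyl)-4-methoxyphenoxy]benzyl}tetrahydrothiophenium bromide | [Br-].COc1ccc(Oc2cccc(C[S+]3CCCC3)c2)c(/C=C\c2ccc(Oc3cc(C=O)ccc3OC)cc2)c1 | intermediate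
12 | sulfonium benzylide derived from 11 (carbanion on the D-ring benzylic carbon) | COc1ccc(Oc2cccc([CH-][S+]3CCCC3)c2)c(/C=C\c2ccc(Oc3cc(C=O)ccc3OC)cc2)c1 | intermediate
13 | macrocycle with (Z)-CH=CH between A and B and a trans-oxirane between C and D; racemic, (S,S) drawn | COc1ccc2c(c1)/C=C\c1ccc(cc1)Oc1cc(ccc1OC)[C@@H]1O[C@H]1c1cccc(c1)O2 | intermediate
14 | macrocycle with a saturated A/B bridge and a C–CH2–CH(OH)–D bridge; racemic, (R) drawn | COc1ccc2c(c1)CCc1ccc(cc1)Oc1cc(ccc1OC)C[C@@H](O)c1cccc(c1)O2 | intermediate
15 | O,O'-dimethyl ether of the target | COc1ccc2c(c1)CCc1ccc(cc1)Oc1cc(ccc1OC)CCc1cccc(c1)O2 | intermediate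
16 | target CNP0135015.0 (achiral) | Oc1ccc2c(c1)CCc1ccc(cc1)Oc1cc(ccc1O)CCc1cccc(c1)O2 | target

**Step count and risks**
Total step count: 7. Longest linear sequence: 7.

Step 5 (macrocyclising epoxidation) is the most likely to fail. The risks are oligomerisation, slow closure of the minor E-stilbene isomer, and decay of the ylide at high dilution. The fallback sets out from 9. PPh3 in toluene at reflux gives the seco phosphonium bromide F1. Slow addition of this salt to NaOMe in CH2Cl2 (1 mM) closes only the macrocycle by an intramolecular Wittig reaction, giving the macrocyclic distilbene F2 (Z/E mixture). H2 over Pd/C in EtOAc brings the fallback back to the route at 15.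

Step 6 (oxirane to CH2CH2) is the second risk. The second C–O hydrogenolysis may stall, or acid may trigger rearrangement. The fallback sets out from 14, which is isolated after the neutral hydrogenation stage. The hydroxyl group is removed by ionic hydrogenation through the benzylic cation (Et3SiH, BF3·OEt2, CH2Cl2, −20 °C), and the fallback comes back at 15. New compounds: none F0.

Step 3 (Ullmann coupling of a hindered guaiacol-type phenol beside a free alcohol) is the third risk. The fallback sets out from 6. Miyaura borylation (B2pin2, PdCl2(dppf), KOAc, dioxane, 80 °C) gives the stilbene pinacol boronate F3. This is joined to 7 by an oxidative Chan–Lam–Evans coupling (Cu(OAc)2, pyridine, B(OH)3, air, MeCN, 4 Å MS, 60 °C), and the fallback comes back at 8.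

**Further compounds**
F1 | step 5 | {3-[2-((Z)-2-{4-[5-formyl-2-methoxyphenoxy]phenyl}ethenyl)-4-methoxyphenoxy]benzyl}triphenylphosphonium bromide | [Br-].COc1ccc(Oc2cccc(C[P+](c3ccccc3)(c3ccccc3)c3ccccc3)c2)c(/C=C\c2ccc(Oc3cc(C=O)ccc3OC)cc2)c1
F2 | step 5 | macrocyclic distilbene dimethyl ether (Z,Z drawn, Z/E mixture) | COc1ccc2c(c1)/C=C\c1ccc(cc1)Oc1cc(ccc1OC)/C=C\c1cccc(c1)O2
F3 | step 3 | (3-{4-methoxy-2-[(Z)-2-(4-(4,4,5,5-tetramethyl-1,3,2-dioxaborolan-2-yl)phenyl)ethenyl]phenoxy}phenyl)methanol | COc1ccc(Oc2cccc(CO)c2)c(/C=C\c2ccc(B3OC(C)(C)C(C)(C)O3)cc2)c1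
F0 | step 6 | none | none
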